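**Strategy**

Both γ-pyranone rings are cut at their enol-ether double bonds: C2=C3 in ring C of the 8-linked 4'-methoxyflavone unit and C2''=C3'' in the pyranone of the 6''-linked 7''-methoxyflavone unit. Each bond lies between the C4 ketone and the O1 aryl oxygen, so it can be made by an intramolecular Wittig reaction of a keto-stabilised ylide with an aryl ester on the neighbouring phenol oxygen. One thermolysis therefore closes both heterocycles and brings in the two different B rings. The precursor is a hexa-oxygenated biphenyl bearing two Ph3P=CH–CO groups, a 4-methoxybenzoate on the hindered phenol oxygen and a 4-benzyloxybenzoate on the open one, installed one after the other through a methoxymethyl mask.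

Key step: step 13

Remark: compounds 4, 10 and 13 are assumed to be purchasable. The target SMILES defines no configuration at the biaryl axis, so every biaryl compound is meant without axial control. Unprimed locants refer to the 4'-methoxyflavone unit and doubly primed locants to the 7-methoxyflavone unit.

**Route**

Step 1
Reactants: 1 2,4,6-trihydroxyacetophenone
Product: 2 1-[2,4-bis(benzyloxy)-6-hydroxyphenyl]ethan-1-one
Conditions: BnBr (2.05 equiv), K2CO3, DMF, 0 °C to rt
Reagents that add atoms: benzyl bromide, BrCc1ccccc1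
Why: Williamson etherification should take the para hydroxyl and one ortho hydroxyl, while the last ortho hydroxyl is held in a hydrogen bond to the acetyl carbonyl and is the least nucleophilic, so the di-O-benzyl ether should predominate.

Step 2
Reactants: 2 1-[2,4-bis(benzyloxy)-6-hydroxyphenyl]ethan-1-one
Product: 3 1-[4,6-bis(benzyloxy)-2-hydroxy-3-iodophenyl]ethan-1-one
Conditions: BnMe3N+ ICl2− (1.0 equiv), NaHCO3, CH2Cl2/MeOH, rt
Reagents that add atoms: benzyltrimethylammonium dichloroiodate, C[N+](C)(C)Cc1ccccc1.Cl[I-]Cl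
Why: Electrophilic aromatic iodination should be steered by the free phenol to its ortho carbon, which is also less crowded than the alternative carbon flanked by two benzyloxy groups, and one equivalent of the buffered reagent should deliver a single iodine.

Step 3
Reactants: 4 1-(2,6-dihydroxy-4-methoxyphenyl)ethan-1-one
Product: 5 1-[2-hydroxy-4-methoxy-6-(methoxymethoxy)phenyl]ethan-1-one
Conditions: MOMCl (1.1 equiv), i-Pr2NEt, CH2Cl2, 0 °C
Reagents that add atoms: chloromethyl methyl ether, COCCl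
Why: O-alkylation of one of the two equivalent phenols should stop at the monoacetal because the remaining hydroxyl is then locked in the chelate with the ketone.

Step 4
Reactants: 5 1-[2-hydroxy-4-methoxy-6-(methoxymethoxy)phenyl]ethan-1-one
Product: 6 1-[2-hydroxy-3-iodo-4-methoxy-6-(methoxymethoxy)phenyl]ethan-1-one
Conditions: BnMe3N+ ICl2− (1.0 equiv), NaHCO3, CH2Cl2/MeOH, rt
Reagents that add atoms: benzyltrimethylammonium dichloroiodate, C[N+](C)(C)Cc1ccccc1.Cl[I-]Cl
Why: The same phenol-directed electrophilic iodination should place iodine on the carbon between the free hydroxyl and the methoxy group, and the hydrogen carbonate buffer should keep the acid-labile acetal intact.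

Step 5
Reactants: 6 1-[2-hydroxy-3-iodo-4-methoxy-6-(methoxymethoxy)phenyl]ethan-1-one
Product: 7 1-[2-(benzyloxy)-3-iodo-4-methoxy-6-(methoxymethoxy)phenyl]ethan-1-one
Conditions: BnBr, K2CO3, DMF, 50 °C
Reagents that add atoms: benzyl bromide, BrCc1ccccc1
Why: Williamson benzylation of the only free (chelated) phenol proceeds on gentle warming in a dipolar solvent and fixes the future 5''-oxygen as a benzyl ether.

Step 6
Reactants: 7 1-[2-(benzyloxy)-3-iodo-4-methoxy-6-(methoxymethoxy)phenyl]ethan-1-one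
Product: 8 1-[2-(benzyloxy)-4-methoxy-6-(methoxymethoxy)-3-(4,4,5,5-tetramethyl-1,3,2-dioxaborolan-2-yl)phenyl]ethan-1-one
Conditions: HBpin, PdCl2(MeCN)2 (3 mol %), SPhos, Et3N, 1,4-dioxane, 80 °C
Reagents that add atoms: pinacolborane, [H]B1OC(C)(C)C(C)(C)O1
Why: Palladium-catalysed borylation of an aryl iodide with pinacolborane (Masuda–Miyaura type) is dependable for doubly ortho-substituted halides when the bulky, electron-rich SPhos ligand is used, and the ketone, benzyl ether and acetal are tolerated.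

Step 7
Reactants: 3 1-[4,6-bis(benzyloxy)-2-hydroxy-3-iodophenyl]ethan-1-one; 8 1-[2-(benzyloxy)-4-methoxy-6-(methoxymethoxy)-3-(4,4,5,5-tetramethyl-1,3,2-dioxaborolan-2-yl)phenyl]ethan-1-one
Product: 9 1,1'-[2',4,6-tris(benzyloxy)-2-hydroxy-6'-methoxy-4'-(methoxymethoxy)[1,1'-biphenyl]-3,3'-diyl]di(ethan-1-one)
Conditions: Pd2(dba)3 (2.5 mol %), SPhos (10 mol %), K3PO4, toluene/H2O (10:1), 100 °C
Reagents that add atoms: none
Why: Suzuki–Miyaura cross-coupling with a dialkylbiarylphosphine ligand is the standard way to join two doubly ortho-substituted arenes, the iodide should undergo oxidative addition even as its phenoxide, and the phosphate base leaves the acetal and benzyl ethers intact.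

Step 8
Reactants: 9 1,1'-[2',4,6-tris(benzyloxy)-2-hydroxy-6'-methoxy-4'-(methoxymethoxy)[1,1'-biphenyl]-3,3'-diyl]di(ethan-1-one); 10 4-methoxybenzoyl chloride
Product: 11 3,3'-diacetyl-2',4,6-tris(benzyloxy)-6'-methoxy-4'-(methoxymethoxy)[1,1'-biphenyl]-2-yl 4-methoxybenzoate
Conditions: Et3N, DMAP (0.2 equiv), CH2Cl2, 0 °C to rt
Reagents that add atoms: 4-methoxybenzoyl chloride (10), COc1ccc(C(=O)Cl)cc1
Why: DMAP-catalysed acylation should esterify the hindered phenol cleanly because it is the only free hydroxyl in the molecule, the other ring oxygen destined for a pyranone being masked as the acetal.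

Step 9
Reactants: 11 3,3'-diacetyl-2',4,6-tris(benzyloxy)-6'-methoxy-4'-(methoxymethoxy)[1,1'-biphenyl]-2-yl 4-methoxybenzoate
Product: 12 3,3'-diacetyl-2',4,6-tris(benzyloxy)-4'-hydroxy-6'-methoxy[1,1'-biphenyl]-2-yl 4-methoxybenzoate
Conditions: ZnBr2, n-PrSH, CH2Cl2, 0 °C
Reagents that add atoms: none
Why: Lewis-acid-promoted cleavage of the aryl methoxymethyl ether with a thiol that captures the methoxymethyl cation is fast, aprotic and non-basic, so the aryl ester, the benzyl ethers and the electron-rich rings should be spared.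

Step 10
Reactants: 12 3,3'-diacetyl-2',4,6-tris(benzyloxy)-4'-hydroxy-6'-methoxy[1,1'-biphenyl]-2-yl 4-methoxybenzoate; 13 4-(benzyloxy)benzoyl chloride
Product: 14 3,3'-diacetyl-2',4,6-tris(benzyloxy)-4'-{[4-(benzyloxy)benzoyl]oxy}-6'-methoxy[1,1'-biphenyl]-2-yl 4-methoxybenzoate
Conditions: Et3N, DMAP (0.2 equiv), CH2Cl2, 0 °C to rt
Reagents that add atoms: 4-(benzyloxy)benzoyl chloride (13), O=C(Cl)c1ccc(OCc2ccccc2)cc1
Why: DMAP-catalysed acylation of the newly freed, unhindered phenol should install the second aroyl group without ambiguity, since the first ester already occupies the other phenol oxygen.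

Step 11
Reactants: 14 3,3'-diacetyl-2',4,6-tris(benzyloxy)-4'-{[4-(benzyloxy)benzoyl]oxy}-6'-methoxy[1,1'-biphenyl]-2-yl 4-methoxybenzoate
Product: 16 3,3'-bis(bromoacetyl)-2',4,6-tris(benzyloxy)-4'-{[4-(benzyloxy)benzoyl]oxy}-6'-methoxy[1,1'-biphenyl]-2-yl 4-methoxybenzoate, via bis(trimethylsilyl enol ether) 15 (not isolated)
Conditions: TMSOTf, Et3N, CH2Cl2, 0 °C; solvent switch; NBS (2.05 equiv), THF, −78 °C
Reagents that add atoms: N-bromosuccinimide, O=C1CCC(=O)N1Br; trimethylsilyl triflate, C[Si](C)(C)OS(=O)(=O)C(F)(F)F (silicon in 15 only)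
Why: Soft enolisation of both methyl ketones followed by bromination of the silyl enol ethers should outpace attack of the brominating agent on the free C–H positions of the alkoxy-rich rings, and the absence of a free ortho phenol excludes closure to a benzofuranone.

Step 12
Reactants: 16 3,3'-bis(bromoacetyl)-2',4,6-tris(benzyloxy)-4'-{[4-(benzyloxy)benzoyl]oxy}-6'-methoxy[1,1'-biphenyl]-2-yl 4-methoxybenzoate
Product: 18 2',4,6-tris(benzyloxy)-4'-{[4-(benzyloxy)benzoyl]oxy}-6'-methoxy-3,3'-bis[(triphenyl-λ5-phosphanylidene)acetyl][1,1'-biphenyl]-2-yl 4-methoxybenzoate, via bis(phosphonium bromide) 17 (not isolated)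
Conditions: PPh3 (2.2 equiv), MeCN/toluene, 40 °C; then 1 M Na2CO3 (aq), CH2Cl2, 0 °C
Reagents that add atoms: triphenylphosphine, c1ccc(cc1)P(c1ccccc1)c1ccccc1
Why: SN2 quaternisation of the two primary α-bromoketones followed by deprotonation of the acidic phenacylphosphonium salts with cold aqueous carbonate is the standard entry to keto-stabilised ylides, and the brief, cold, biphasic base treatment should leave both aryl esters intact.

Step 13
Reactants: 18 2',4,6-tris(benzyloxy)-4'-{[4-(benzyloxy)benzoyl]oxy}-6'-methoxy-3,3'-bis[(triphenyl-λ5-phosphanylidene)acetyl][1,1'-biphenyl]-2-yl 4-methoxybenzoate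
Product: 19 5,7-bis(benzyloxy)-8-{5-(benzyloxy)-2-[4-(benzyloxy)phenyl]-7-methoxy-4-oxo-4H-chromen-6-yl}-2-(4-methoxyphenyl)-4H-chromen-4-one
Conditions: toluene (0.01 M), 110 °C, argon
Reagents that add atoms: none
Why: Each ketone-stabilised ylide carbon adds to the carbonyl carbon of the aroyl ester on the adjacent ring oxygen, the betaine collapses to an oxaphosphetane, and loss of Ph3P=O leaves the C2=C3 (respectively C2''=C3'') enol-ether double bond inside the new 4-pyranone. The closest known reaction type is the intramolecular Wittig olefination of the ester carbonyl in (2-acyloxyphenacylidene)triphenylphosphoranes, an established chromone and flavone synthesis that is simply required twice here. Each of the two rings closes in a 6-exo-trig mode, the ylide carbon attacking an ester C=O that lies outside the forming six-membered ring. No stereocentre is formed and the biaryl axis is not controlled. The step needs each ylide to react only with its own ester and to olefinate instead of merely transferring the acyl group; the six-membered transition state next to each ylide is far easier to reach than any contact across the twisted, tetra-ortho-substituted axis, and the position of each ring oxygen is already fixed by the phenol that bears the ester. The medium is neutral and free of base, so the benzyl and methyl ethers are untouched.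

Step 14
Reactants: 19 5,7-bis(benzyloxy)-8-{5-(benzyloxy)-2-[4-(benzyloxy)phenyl]-7-methoxy-4-oxo-4H-chromen-6-yl}-2-(4-methoxyphenyl)-4H-chromen-4-one
Product: 20 5,7-dihydroxy-8-[5-hydroxy-2-(4-hydroxyphenyl)-7-methoxy-4-oxo-4H-chromen-6-yl]-2-(4-methoxyphenyl)-4H-chromen-4-one
Conditions: H2 (1 atm), 10% Pd/C, THF/MeOH, rt
Reagents that add atoms: none
Why: Catalytic hydrogenolysis should remove all four benzyl ethers under neutral conditions that leave the two methyl ethers and the vinylogous-ester C2=C3 bonds of the flavone rings unchanged.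

**Compound list**

1 | 2,4,6-trihydroxyacetophenone | CC(=O)c1c(O)cc(O)cc1O | starting material
2 | 1-[2,4-bis(benzyloxy)-6-hydroxyphenyl]ethan-1-one | CC(=O)c1c(O)cc(OCc2ccccc2)cc1OCc1ccccc1 | intermediate
3 | 1-[4,6-bis(benzyloxy)-2-hydroxy-3-iodophenyl]ethan-1-one | CC(=O)c1c(O)c(I)c(OCc2ccccc2)cc1OCc1ccccc1 | intermediate
4 | 1-(2,6-dihydroxy-4-methoxyphenyl)ethan-1-one | COc1cc(O)c(C(C)=O)c(O)c1 | starting material
5 | 1-[2-hydroxy-4-methoxy-6-(methoxymethoxy)phenyl]ethan-1-one | COCOc1cc(OC)cc(O)c1C(C)=O | intermediate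
6 | 1-[2-hydroxy-3-iodo-4-methoxy-6-(methoxymethoxy)phenyl]ethan-1-one | COCOc1cc(OC)c(I)c(O)c1C(C)=O | intermediate
7 | 1-[2-(benzyloxy)-3-iodo-4-methoxy-6-(methoxymethoxy)phenyl]ethan-1-one | COCOc1cc(OC)c(I)c(OCc2ccccc2)c1C(C)=O | intermediate
8 | 1-[2-(benzyloxy)-4-methoxy-6-(methoxymethoxy)-3-(4,4,5,5-tetramethyl-1,3,2-dioxaborolan-2-yl)phenyl]ethan-1-one | COCOc1cc(OC)c(B2OC(C)(C)C(C)(C)O2)c(OCc2ccccc2)c1C(C)=O | intermediate
9 | 1,1'-[2',4,6-tris(benzyloxy)-2-hydroxy-6'-methoxy-4'-(methoxymethoxy)[1,1'-biphenyl]-3,3'-diyl]di(ethan-1-one) | CC(=O)c1c(O)c(-c2c(OC)cc(OCOC)c(C(C)=O)c2OCc2ccccc2)c(OCc2ccccc2)cc1OCc1ccccc1 | intermediate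
10 | 4-methoxybenzoyl chloride | COc1ccc(C(=O)Cl)cc1 | starting material
11 | 3,3'-diacetyl-2',4,6-tris(benzyloxy)-6'-methoxy-4'-(methoxymethoxy)[1,1'-biphenyl]-2-yl 4-methoxybenzoate | CC(=O)c1c(OC(=O)c2ccc(OC)cc2)c(-c2c(OC)cc(OCOC)c(C(C)=O)c2OCc2ccccc2)c(OCc2ccccc2)cc1OCc1ccccc1 | intermediate
12 | 3,3'-diacetyl-2',4,6-tris(benzyloxy)-4'-hydroxy-6'-methoxy[1,1'-biphenyl]-2-yl 4-methoxybenzoate | CC(=O)c1c(OC(=O)c2ccc(OC)cc2)c(-c2c(OC)cc(O)c(C(C)=O)c2OCc2ccccc2)c(OCc2ccccc2)cc1OCc1ccccc1 | intermediate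
13 | 4-(benzyloxy)benzoyl chloride | O=C(Cl)c1ccc(OCc2ccccc2)cc1 | starting material
14 | 3,3'-diacetyl-2',4,6-tris(benzyloxy)-4'-{[4-(benzyloxy)benzoyl]oxy}-6'-methoxy[1,1'-biphenyl]-2-yl 4-methoxybenzoate | CC(=O)c1c(OC(=O)c2ccc(OC)cc2)c(-c2c(OC)cc(OC(=O)c3ccc(OCc4ccccc4)cc3)c(C(C)=O)c2OCc2ccccc2)c(OCc2ccccc2)cc1OCc1ccccc1 | intermediate
15 | bis(trimethylsilyl enol ether) of 14 (both acetyl groups as 1-(trimethylsilyloxy)ethenyl) | C=C(O[Si](C)(C)C)c1c(OC(=O)c2ccc(OC)cc2)c(-c2c(OC)cc(OC(=O)c3ccc(OCc4ccccc4)cc3)c(C(=C)O[Si](C)(C)C)c2OCc2ccccc2)c(OCc2ccccc2)cc1OCc1ccccc1 | intermediate (not isolated)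
16 | 3,3'-bis(bromoacetyl)-2',4,6-tris(benzyloxy)-4'-{[4-(benzyloxy)benzoyl]oxy}-6'-methoxy[1,1'-biphenyl]-2-yl 4-methoxybenzoate | O=C(CBr)c1c(OC(=O)c2ccc(OC)cc2)c(-c2c(OC)cc(OC(=O)c3ccc(OCc4ccccc4)cc3)c(C(=O)CBr)c2OCc2ccccc2)c(OCc2ccccc2)cc1OCc1ccccc1 | intermediate
17 | bis(triphenylphosphonium) dibromide from 16 (each CH2Br replaced by CH2PPh3+ Br−) | O=C(C[P+](c1ccccc1)(c1ccccc1)c1ccccc1)c1c(OC(=O)c2ccc(OC)cc2)c(-c2c(OC)cc(OC(=O)c3ccc(OCc4ccccc4)cc3)c(C(=O)C[P+](c3ccccc3)(c3ccccc3)c3ccccc3)c2OCc2ccccc2)c(OCc2ccccc2)cc1OCc1ccccc1.[Br-].[Br-] | intermediate (not isolated)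
18 | 2',4,6-tris(benzyloxy)-4'-{[4-(benzyloxy)benzoyl]oxy}-6'-methoxy-3,3'-bis[(triphenyl-λ5-phosphanylidene)acetyl][1,1'-biphenyl]-2-yl 4-methoxybenzoate | COc1ccc(cc1)C(=O)Oc1c(C(=O)C=P(c2ccccc2)(c2ccccc2)c2ccccc2)c(OCc2ccccc2)cc(OCc2ccccc2)c1-c1c(OC)cc(OC(=O)c2ccc(OCc3ccccc3)cc2)c(C(=O)C=P(c2ccccc2)(c2ccccc2)c2ccccc2)c1OCc1ccccc1 | intermediate
19 | 5,7-bis(benzyloxy)-8-{5-(benzyloxy)-2-[4-(benzyloxy)phenyl]-7-methoxy-4-oxo-4H-chromen-6-yl}-2-(4-methoxyphenyl)-4H-chromen-4-one | COc1ccc(-c2cc(=O)c3c(OCc4ccccc4)cc(OCc4ccccc4)c(-c4c(OC)cc5oc(-c6ccc(OCc7ccccc7)cc6)cc(=O)c5c4OCc4ccccc4)c3o2)cc1 | intermediate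
20 | 5,7-dihydroxy-8-[5-hydroxy-2-(4-hydroxyphenyl)-7-methoxy-4-oxo-4H-chromen-6-yl]-2-(4-methoxyphenyl)-4H-chromen-4-one | COc1ccc(-c2cc(=O)c3c(O)cc(O)c(-c4c(OC)cc5oc(-c6ccc(O)cc6)cc(=O)c5c4O)c3o2)cc1 | target

**Step count**

Total step count: 14. Longest linear sequence: 12 steps (steps 3 to 14, from compound 4).

**Steps most likely to fail**

Step 13. The olefination may stall at the crowded ester beside the biaryl axis, or the ylide may simply take over the acyl group with loss of the phenoxide, so that one or both rings stay open. The fallback sets out from diester 14. A twofold Baker–Venkataraman O-to-C aroyl shift (LiHMDS, THF, −78 to 0 °C) would give the bis(1,3-diketone) diphenol F1. Acid-catalysed cyclodehydration (p-TsOH, toluene, 90 °C) would then close both pyranones, and the sequence comes back to the route at compound 19.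

Step 7. Protodeboronation of the doubly ortho-alkoxylated boronate may outrun transmetalation to the hindered arylpalladium species, and the chelating phenoxide of the iodide may slow or sequester the catalyst. The fallback sets out from compounds 3 and 7. Phenol 3 would be acetylated (Ac2O, pyridine, DMAP) to the aryl acetate F2. Iodide 7 would be turned into the arylzinc iodide F3 by zinc insertion (Zn dust, LiCl, THF, 50 °C). A water-free Negishi coupling of the two (Pd2(dba)3, SPhos, THF/NMP, 65 °C) would give the biaryl acetate F4, and methanolysis (K2CO3, MeOH, rt) returns to the route at compound 9.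

Step 11. The brominating agent may attack the free aromatic C–H positions of the alkoxy-rich rings, or brominate a side chain twice, instead of giving clean monobromination at each enol ether. The fallback sets out from compound 14 through its bis(silyl enol ether) 15 and avoids electrophilic halogen altogether. Oxidative α-sulfonyloxylation with [hydroxy(tosyloxy)iodo]benzene (CH2Cl2, rt) would give the bis(tosyloxyacetyl) diester F5. Displacement with PPh3 (MeCN, 60 °C) would give the bis(phosphonium tosylate) F6, and cold aqueous Na2CO3 returns to the route at compound 18.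

**Further compounds**

F1 | step 13 | 1-{2',4,6-tris(benzyloxy)-2,4'-dihydroxy-6'-methoxy-3'-[3-(4-(benzyloxy)phenyl)-3-oxopropanoyl][1,1'-biphenyl]-3-yl}-3-(4-methoxyphenyl)propane-1,3-dione | COc1ccc(cc1)C(=O)CC(=O)c1c(O)c(-c2c(OC)cc(O)c(C(=O)CC(=O)c3ccc(OCc4ccccc4)cc3)c2OCc2ccccc2)c(OCc2ccccc2)cc1OCc1ccccc1
F2 | step 7 | 6-acetyl-3,5-bis(benzyloxy)-2-iodophenyl acetate | CC(=O)Oc1c(I)c(OCc2ccccc2)cc(OCc2ccccc2)c1C(C)=O
F3 | step 7 | [3-acetyl-2-(benzyloxy)-6-methoxy-4-(methoxymethoxy)phenyl]zinc iodide | COCOc1cc(OC)c([Zn]I)c(OCc2ccccc2)c1C(C)=O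
F4 | step 7 | 3,3'-diacetyl-2',4,6-tris(benzyloxy)-6'-methoxy-4'-(methoxymethoxy)[1,1'-biphenyl]-2-yl acetate | CC(=O)Oc1c(C(C)=O)c(OCc2ccccc2)cc(OCc2ccccc2)c1-c1c(OC)cc(OCOC)c(C(C)=O)c1OCc1ccccc1
F5 | step 11 | 2',4,6-tris(benzyloxy)-4'-{[4-(benzyloxy)benzoyl]oxy}-6'-methoxy-3,3'-bis[(tosyloxy)acetyl][1,1'-biphenyl]-2-yl 4-methoxybenzoate | Cc1ccc(cc1)S(=O)(=O)OCC(=O)c1c(OC(=O)c2ccc(OC)cc2)c(-c2c(OC)cc(OC(=O)c3ccc(OCc4ccccc4)cc3)c(C(=O)COS(=O)(=O)c3ccc(C)cc3)c2OCc2ccccc2)c(OCc2ccccc2)cc1OCc1ccccc1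
F6 | step 11 | bis(triphenylphosphonium) ditosylate corresponding to 17 | O=C(C[P+](c1ccccc1)(c1ccccc1)c1ccccc1)c1c(OC(=O)c2ccc(OC)cc2)c(-c2c(OC)cc(OC(=O)c3ccc(OCc4ccccc4)cc3)c(C(=O)C[P+](c3ccccc3)(c3ccccc3)c3ccccc3)c2OCc2ccccc2)c(OCc2ccccc2)cc1OCc1ccccc1.Cc1ccc(cc1)S(=O)(=O)[O-].Cc1ccc(cc1)S(=O)(=O)[O-]
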